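The tetralin is cut at both aryl–alkyl bonds of the anisole ring (ring A), C8a–C1 and C4a–C4. Ring A then becomes 3-methoxybenzyne, and C1–C4 with the carbinol oxygen become the ring of a 2-(naphthyl)furan. One aryne Diels–Alder reaction forms both bonds and leaves the C1 oxygen bridged to C4. The step exploits the C5 methoxy group beside C4a. This group polarises the triple bond, so the free furan carbon bonds to C8a and the naphthyl-bearing carbon to C4a. Hydride opening of the bridge at C4 with retention then sets the trans 1,4-relationship. A lipase resolution delivers the (1S,4R) enantiomer.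

Key step: step 3

Assumption: 8-methoxynaphthalen-1-ol, 2-bromofuran and 3-methoxy-2-(trimethylsilyl)phenyl trifluoromethanesulfonate are taken as catalogue compounds; every racemate is drawn as the enantiomer that leads to the target, and the tetralin numbering of the target (C1 carbinol, C4 naphthyl-bearing, C5 methoxy-bearing) is used for all intermediates.

Step 1
Reactants: 1 8-methoxynaphthalen-1-ol
Product: 2 8-methoxynaphthalen-1-yl diethylcarbamate
Conditions: NaH, Et2NC(O)Cl, THF, 0 °C to reflux
Reagents that add atoms: diethylcarbamoyl chloride, CCN(CC)C(=O)Cl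
Why: O-Carbamoylation (nucleophilic acyl substitution) of the sodium naphtholate masks the phenol against O-arylation by the aryne and installs the strongest oxygen-based group for directed lithiation; no stereocentre is formed.

Step 2
Reactants: 2 8-methoxynaphthalen-1-yl diethylcarbamate; 3 2-bromofuran
Product: 6 2-(furan-2-yl)-8-methoxynaphthalen-1-yl diethylcarbamate, via aryllithium 4 (not isolated), via arylzinc chloride 5 (not isolated)
Conditions: s-BuLi, TMEDA, THF, −78 °C; ZnCl2, −78 °C to rt; 3, Pd(PPh3)4 (5 mol %), 50 °C
Reagents that add atoms: none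
Why: Directed ortho-metalation goes to C2 of the naphthalene because the carbamate outranks the methoxy group as director and the peri position is occupied, zinc exchange at −78 °C forestalls the anionic ortho-Fries shift, and Negishi coupling with zerovalent palladium joins C2 of the furan without regiochemical ambiguity; no stereocentre is formed.

Step 3
Reactants: 6 2-(furan-2-yl)-8-methoxynaphthalen-1-yl diethylcarbamate; 7 3-methoxy-2-(trimethylsilyl)phenyl trifluoromethanesulfonate
Product: 9 rac-8-methoxy-2-[(1S,4S)-8-methoxy-1,4-dihydro-1,4-epoxynaphthalen-1-yl]naphthalen-1-yl diethylcarbamate, via 3-methoxybenzyne 8 (not isolated)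
Conditions: CsF, MeCN, rt (7 in slight excess)
Reagents that add atoms: none
Why: Fluoride strips the silyl group of 7, triflate leaves, and the free aryne 8 is taken up by the furan ring of 6 in a concerted but asynchronous [4+2] cycloaddition (aryne Diels–Alder reaction); the closest known cases are the additions of 3-alkoxybenzynes and of the strongly polarised 6,7-indolynes to 2-substituted furans, in which donor groups on the furan favour the more crowded adduct. The cycloaddition closes the six-membered carbocycle C8a–C1–C2–C3–C4–C4a and with it the 7-oxabicyclo[2.2.1]heptadiene, both sigma bonds forming suprafacially on one face of the furan. The side of addition follows from the methoxy group beside the triple bond: its inductive pull bends the aryne so that the carbon next to it (future C4a) is pinched and carries the growing negative charge while the remote carbon (future C8a) is widened and electrophilic, and the furan answers with its largest HOMO coefficient at the unsubstituted C5 while the positive charge growing at C2 is spread into the oxygenated naphthyl group; hence furan C5 bonds first to C8a and furan C2 closes onto C4a. The two bridgehead stereocentres C1 and C4 are tied to each other by the oxygen bridge, so only one relative configuration can form, and since the two furan faces are equivalent 9 is racemic. The step needs regioselectivity against the steric push between the naphthyl and methoxy groups, which is softened because the C2–C4a bond is still long in the transition state and the O-methyl group can turn away, and it needs chemoselectivity for the furan over the naphthalene, secured by the much lower aromatic stabilisation of furan and by the carbamate, which blocks O-arylation. The minor regioisomer should be separable by chromatography on base-washed silica.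

Step 4
Reactants: 9 rac-8-methoxy-2-[(1S,4S)-8-methoxy-1,4-dihydro-1,4-epoxynaphthalen-1-yl]naphthalen-1-yl diethylcarbamate
Product: 10 rac-8-methoxy-2-[(1S,4S)-8-methoxy-1,2,3,4-tetrahydro-1,4-epoxynaphthalen-1-yl]naphthalen-1-yl diethylcarbamate
Conditions: H2 (1 atm), Pd/C, K2CO3 (trace), EtOAc, rt, stopped after one equivalent of H2
Reagents that add atoms: none
Why: Heterogeneous syn-hydrogenation of the strained bicyclic alkene is much faster than benzylic C–O hydrogenolysis under buffered neutral conditions, leaves both bridgehead stereocentres untouched and closes the acid-triggered escape route to a 4-aryl-1-naphthol.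

Step 5
Reactants: 10 rac-8-methoxy-2-[(1S,4S)-8-methoxy-1,2,3,4-tetrahydro-1,4-epoxynaphthalen-1-yl]naphthalen-1-yl diethylcarbamate
Product: 12 rac-(1S,4R)-4-(1-hydroxy-8-methoxynaphthalen-2-yl)-5-methoxy-1,2,3,4-tetrahydronaphthalen-1-ol, via bridged naphthol 11 (not isolated)
Conditions: LiAlH4, AlCl3 (1:1, premixed), Et2O/THF, 0 °C to rt; aq. potassium sodium tartrate
Reagents that add atoms: none
Why: Mixed-hydride (chloroalane) reduction: hydride first cleaves the aryl carbamate as LiAlH4 does, the Lewis-acidic aluminium on the bridge oxygen then ionises only the C4–O bond (tertiary, doubly benzylic, pushed by the ortho naphtholate and the C5 methoxy group, whereas the C1–O bond is secondary and meta to that group), and the O–Al–H unit that stays on the C1 oxygen hands hydride to C4 on the face the oxygen has just left, as in the retentive aluminium hydride cleavage of bicyclic ketals, so that H-4 ends cis and the naphthyl group trans to the C1 hydroxyl.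

Step 6
Reactants: 12 rac-(1S,4R)-4-(1-hydroxy-8-methoxynaphthalen-2-yl)-5-methoxy-1,2,3,4-tetrahydronaphthalen-1-ol
Product: 13 (1S,4R)-4-(1-hydroxy-8-methoxynaphthalen-2-yl)-5-methoxy-1,2,3,4-tetrahydronaphthalen-1-ol
Conditions: Candida antarctica lipase B (immobilised), vinyl acetate, t-BuOMe, 35 °C, run to just past half conversion; chromatography
Reagents that add atoms: none
Why: Lipase-catalysed acylative kinetic resolution: the size rule for secondary alcohols (ring A as the large, the C2 methylene as the medium group) predicts fast acetylation of the (1R) enantiomer, as for 1-tetralol itself, while the hindered, hydrogen-bonded naphthol is not acylated, so the (1S,4R) alcohol stays unchanged and is separated from the (1R,4S) acetate; no stereocentre is formed, the absolute configuration is selected here.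

Compound list
1 | 8-methoxynaphthalen-1-ol | COc1cccc2cccc(O)c12 | starting material
2 | 8-methoxynaphthalen-1-yl diethylcarbamate | CCN(CC)C(=O)Oc1cccc2cccc(OC)c12 | intermediate
3 | 2-bromofuran | Brc1ccco1 | starting material
4 | 1-(diethylcarbamoyloxy)-8-methoxynaphthalen-2-yllithium (not isolated) | [Li]c1ccc2cccc(OC)c2c1OC(=O)N(CC)CC | intermediate
5 | 1-(diethylcarbamoyloxy)-8-methoxynaphthalen-2-ylzinc chloride (not isolated) | Cl[Zn]c1ccc2cccc(OC)c2c1OC(=O)N(CC)CC | intermediate
6 | 2-(furan-2-yl)-8-methoxynaphthalen-1-yl diethylcarbamate | CCN(CC)C(=O)Oc1c(-c2ccco2)ccc2cccc(OC)c12 | intermediate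
7 | 3-methoxy-2-(trimethylsilyl)phenyl trifluoromethanesulfonate | COc1cccc(OS(=O)(=O)C(F)(F)F)c1[Si](C)(C)C | starting material
8 | 3-methoxybenzyne (1-methoxy-2,3-didehydrobenzene, not isolated) | COC1=CC=CC#C1 | intermediate
9 | rac-8-methoxy-2-[(1S,4S)-8-methoxy-1,4-dihydro-1,4-epoxynaphthalen-1-yl]naphthalen-1-yl diethylcarbamate (racemate) | COc1cccc2c1[C@@]1(c3ccc4cccc(OC)c4c3OC(=O)N(CC)CC)C=C[C@@H]2O1 | intermediate
10 | rac-8-methoxy-2-[(1S,4S)-8-methoxy-1,2,3,4-tetrahydro-1,4-epoxynaphthalen-1-yl]naphthalen-1-yl diethylcarbamate (racemate) | COc1cccc2c1[C@@]1(c3ccc4cccc(OC)c4c3OC(=O)N(CC)CC)CC[C@@H]2O1 | intermediate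
11 | rac-8-methoxy-2-[(1S,4S)-8-methoxy-1,2,3,4-tetrahydro-1,4-epoxynaphthalen-1-yl]naphthalen-1-ol (racemate, present as its aluminium naphtholate, not isolated) | COc1cccc2c1[C@@]1(c3ccc4cccc(OC)c4c3O)CC[C@@H]2O1 | intermediate
12 | rac-(1S,4R)-4-(1-hydroxy-8-methoxynaphthalen-2-yl)-5-methoxy-1,2,3,4-tetrahydronaphthalen-1-ol (racemic trans alcohol) | COc1cccc2c1[C@@H](c1ccc3cccc(OC)c3c1O)CC[C@@H]2O | intermediate
13 | (1S,4R)-4-(1-hydroxy-8-methoxynaphthalen-2-yl)-5-methoxy-1,2,3,4-tetrahydronaphthalen-1-ol (single enantiomer) | COc1cccc2c1[C@@H](c1ccc3cccc(OC)c3c1O)CC[C@@H]2O | target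

Total step count: 6. Longest linear sequence: 6 steps (1 to 13).

Steps most likely to fail

Step 3. Steric repulsion between the naphthyl group and the methoxy group may erode or overturn the electronic preference, which would mean poor regioselectivity.
- The fallback sets out from 6 and uses a harder-pulling group beside the triple bond. The aryne is 3-(trifluoromethylsulfonyloxy)benzyne, released by CsF in MeCN from commercial 2-(trimethylsilyl)-1,3-phenylene bis(trifluoromethanesulfonate). It is more strongly distorted in the same sense.
- The cycloaddition should give the 8-triflyloxy cycloadduct F1.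
- Hydrogenation (H2, Pd/C, EtOAc) should give the saturated triflate F2.
- S–O cleavage with Et4NOH in dioxane at rt should give the phenol F3.
- O-methylation (MeI, K2CO3, acetone, rt) comes back to the route at 10.

Step 5. External hydride, or hydride from the aluminium naphtholate, may reach the planar C4 centre from the face away from the C1 oxygen. That would mean loss of facial selectivity. Proton loss from C3 may also compete.
- The fallback sets out from 10 and separates opening from reduction.
- TMSOTf and 2,6-lutidine in CH2Cl2 at −78 °C should open the bridge by elimination. This is the silyl triflate–amine opening known for epoxides, and it should give the dihydronaphthalene silyl ether F4.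
- K2CO3 in MeOH frees the homoallylic alcohol F5.
- Hydroxyl-directed hydrogenation with [Ir(cod)(PCy3)(py)]PF6 and H2 in CH2Cl2 adds hydrogen to C3=C4 on the face of the C1 hydroxyl. It should give the trans carbamate alcohol F6.
- LiAlH4 in THF removes the carbamate and comes back to the route at 12.

Step 6. The remote naphthyl group may slow the enzyme or blunt its discrimination between the enantiomers, leaving an incomplete resolution.
- The fallback sets out from 12 and uses covalent diastereomers.
- Steglich esterification of the secondary alcohol uses (S)-2-methoxy-2-phenylacetic acid, dicyclohexylcarbodiimide and DMAP in CH2Cl2. It should give the (1S,4R) mandelate ester F7 and the (1R,4S) mandelate ester F8, which are separated by chromatography or crystallisation.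
- LiOH in THF/H2O cleaves F7 and comes back to the route at 13.

Further compounds
F1 | step 3 | rac-8-methoxy-2-[(1S,4S)-8-(trifluoromethylsulfonyloxy)-1,4-dihydro-1,4-epoxynaphthalen-1-yl]naphthalen-1-yl diethylcarbamate | O=S(=O)(Oc1cccc2c1[C@@]1(c3ccc4cccc(OC)c4c3OC(=O)N(CC)CC)C=C[C@@H]2O1)C(F)(F)F
F2 | step 3 | rac-8-methoxy-2-[(1S,4S)-8-(trifluoromethylsulfonyloxy)-1,2,3,4-tetrahydro-1,4-epoxynaphthalen-1-yl]naphthalen-1-yl diethylcarbamate | O=S(=O)(Oc1cccc2c1[C@@]1(c3ccc4cccc(OC)c4c3OC(=O)N(CC)CC)CC[C@@H]2O1)C(F)(F)F
F3 | step 3 | rac-2-[(1S,4S)-8-hydroxy-1,2,3,4-tetrahydro-1,4-epoxynaphthalen-1-yl]-8-methoxynaphthalen-1-yl diethylcarbamate | Oc1cccc2c1[C@@]1(c3ccc4cccc(OC)c4c3OC(=O)N(CC)CC)CC[C@@H]2O1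
F4 | step 5 | rac-8-methoxy-2-[(4S)-8-methoxy-4-(trimethylsilyloxy)-3,4-dihydronaphthalen-1-yl]naphthalen-1-yl diethylcarbamate | COc1cccc2c1C(c1ccc3cccc(OC)c3c1OC(=O)N(CC)CC)=CC[C@@H]2O[Si](C)(C)C
F5 | step 5 | rac-2-[(4S)-4-hydroxy-8-methoxy-3,4-dihydronaphthalen-1-yl]-8-methoxynaphthalen-1-yl diethylcarbamate | COc1cccc2c1C(c1ccc3cccc(OC)c3c1OC(=O)N(CC)CC)=CC[C@@H]2O
F6 | step 5 | rac-2-[(1R,4S)-4-hydroxy-8-methoxy-1,2,3,4-tetrahydronaphthalen-1-yl]-8-methoxynaphthalen-1-yl diethylcarbamate | COc1cccc2c1[C@@H](c1ccc3cccc(OC)c3c1OC(=O)N(CC)CC)CC[C@@H]2O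
F7 | step 6 | (1S,4R)-4-(1-hydroxy-8-methoxynaphthalen-2-yl)-5-methoxy-1,2,3,4-tetrahydronaphthalen-1-yl (S)-2-methoxy-2-phenylacetate | COc1cccc2c1[C@@H](c1ccc3cccc(OC)c3c1O)CC[C@@H]2OC(=O)[C@@H](OC)c1ccccc1
F8 | step 6 | (1R,4S)-4-(1-hydroxy-8-methoxynaphthalen-2-yl)-5-methoxy-1,2,3,4-tetrahydronaphthalen-1-yl (S)-2-methoxy-2-phenylacetate | COc1cccc2c1[C@H](c1ccc3cccc(OC)c3c1O)CC[C@H]2OC(=O)[C@@H](OC)c1ccccc1
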